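## The problem

The target, [(1S,2R,3R,6S)-2-(benzoyloxy)-3-hydroxy-7-oxabicyclo[4.1.0]hept-4-en-1-yl]methyl benzoate (14), is a single cyclohexene ring. Its carbons are numbered C1 (quaternary oxirane carbon carrying the C7 methylene benzoate), C2 (CH–OBz), C3 (CH–OH), C4=C5 and C6 (oxirane CH). No carbocycle has to be fused to another; the difficulty lies in four contiguous stereocentres (C1, C2, C3, C6) whose three ring oxygens all lie on one face, the C2 and C3 oxygens being cis and the oxirane syn to both. An external oxidant would approach C1=C6 from the face away from these oxygens, so the oxirane has to be delivered from within by the C2 hydroxyl; C2 and C3 must therefore be set first, in the absolute sense, and then control C1 and C6. The three hydroxyl oxygens end up different (C7 and C2 benzoylated, C3 free), and since O2 and O3 are cis-vicinal an ester can travel between them under base. The vinyl oxirane does not survive protic or Lewis acid, soft nucleophiles or low-valent metals, and the benzoates do not survive alkoxide or hydride. Every cyclohexadiene cis-diol on the way can aromatise by acid-catalysed loss of water or dimerise. A short route is possible because C1–C6 with C7 attached are a masked cyclohexa-1,3-diene (C1=C6 to be epoxidised, C4=C5 kept) with a cis-diol on C2/C3 and a carboxyl-level carbon on the diene terminus C1. This is exactly what remains of a 3-carboxylated 2-pyrone after a cis-dioxygenated alkene has added across its diene termini and the lactone bridge has been expelled.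

## Retrosynthesis

**14 from 13, and 13 from 12 and 10.** The last two cuts are the O3–Si bond and the C2 ester bond. The C2 benzoate is put on when C2–OH is the only free hydroxyl (12), so its position is fixed by constitution and not by selectivity. The neighbouring option, acylating an unprotected 2,3-diol through a cyclic orthoester, would rest on a conformational argument and expose the oxirane to acid. The forward steps must acylate a hindered secondary alcohol with 10 and then remove silicon without acyl shift to O3 or oxirane opening.

**12 from 11.** The two C–O bonds of the oxirane are cut, which removes two stereocentres and returns a diene. Delivery by the free C2 hydroxyl in a metal-catalysed hydroperoxide epoxidation puts the oxygen on the required face and touches only C1=C6, because C4=C5 has no free allylic hydroxyl. Two neighbours were rejected. A peracid on an acetal-protected diene attacks anti to the acetal. A halohydrin sequence would start by electrophilic attack at the diene terminus C4, giving the allyl cation with a tertiary end at C1, and so place the halogen on the wrong carbon.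

**11 from 9 and 10; 9 from 8; 8 from 7; 7 from 6.** These cuts are the C7 ester bond, the C7 oxidation level, the O3–Si bond and the acetal. The order is dictated by stability and selectivity:
- The acetal is removed from 6 while the ester still deactivates the diene toward acid-catalysed dehydration.
- In 7 the C2 hydroxyl is hindered and hydrogen-bonded to the ester, so the distal C3 hydroxyl is silylated (8).
- Reduction gives 9, whose primary hydroxyl is benzoylated before the epoxidation so that only C2–OH can direct.

All of these are functional-group changes on an unchanged skeleton.

**6 from 5, and 5 from 3 and 4.** Reinstalling a lactone bridge between C1 and C4 and cutting C1–C2 and C3–C4 leads to pyrone 4 and dioxole 3, two flat achiral partners. Against a [4+2] cut through C1–C6/C2–C3 or a chiral-pool ring, this one delivers all seven carbons, the C4=C5 bond, the C1=C6 bond at the place where the oxirane will go, and both carbinol centres in one step, with no surplus oxygen to remove later. The symmetric dienophile removes any regiochemical question. The forward reaction must control both the pyrone face and the endo/exo orientation, because the two diastereomeric adducts from one face collapse to enantiomeric dienes after decarboxylative cycloreversion, and it must stay mild enough not to aromatise 6.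

**3 from 2, and 2 from 1.** The enol ether double bond is cut back to an α-chloro ether and the C–Cl bond to a C–H bond of the commercial ketal 1. The only oxygen-activated C–H bonds of 1 are the four equivalent ring hydrogens, so no selectivity is needed beyond stopping at one chlorine.

## Roads not taken

**Alternative 1:** the ring is closed from an open chain by cutting C1–C6 and the C6–O bond of the oxirane.
- Forward key step: the (Z)-allyl tetrahydrothiophenium salt A1 has C1 as the ketone of a 2,2-dimethyl-1,3-dioxan-5-one (acetal across O7 and O2) and a silyl ether on C3. With Cs2CO3 it would give the ylide at C6, whose carbon adds to the C1 ketone; the alkoxide then displaces the sulfide at C6, closing cyclohexene and oxirane together to give A2.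
- Merits: ring and oxirane form in one step. The protecting groups of A2 already separate the two oxygens to be benzoylated (tied in the acetal) from O3. In this respect it is better than the chosen plan, which needs a regioselective silylation.
- Weak points: A1 must be assembled over many steps with C2, C3 and the (Z)-alkene in place. Its C2 is α to the ketone and can epimerise, and the β-silyloxy group can be eliminated under the basic conditions. The face of the ketone reached by the tethered ylide, which decides oxirane syn or anti to O2, is not under reagent control. The acetal of A2 would have to be hydrolysed beside a vinyl oxirane.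
- Comparison: the chosen plan offers a one-step catalytic construction of skeleton and carbinol centres from achiral components, no epimerisable ketone, and no acid after the oxirane is present.

**Alternative 2:** C1–C6 and C2–C3 are cut, giving furan A3 and (E)-3-(benzoyloxy)acrolein A4.
- Forward key step: an endo Diels–Alder reaction catalysed by the triflimide salt of the B-(o-tolyl)oxazaborolidine from diphenylprolinol would give 7-oxanorbornene A5 (formyl endo, benzoate exo). Base-induced opening of the oxygen bridge would later turn the bridge oxygen into the C3 hydroxyl.
- Merits: the C2 benzoate arrives with the dienophile on the correct oxygen and C3–OH emerges free, so no protecting group is needed to tell O2 from O3. This is better than the chosen plan on that point, and the starting materials are simpler.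
- Weak points: furan is a reluctant diene whose adducts revert. A4 is a vinylogous anhydride, an acyl donor and a weak dienophile. After bridge opening, the cyclohexadiene carbaldehyde carries a leaving group and aromatises easily. With C2 already acylated, no hydroxyl is placed to deliver the oxirane syn, so its face would depend on a reagent-controlled epoxidation.
- Comparison: the chosen plan offers a cycloaddition made irreversible by decarboxylation, intermediates at the ester level that resist aromatisation, and a free C2 hydroxyl to steer the oxirane.

**Alternative 3:** no C–C bond is made; the ring comes from shikimic acid A6 and the cuts are the C2–O bond and the two oxirane C–O bonds.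
- Forward key step: the 3-epi-shikimate-derived allylic alcohol A7 (C7 benzoate, C3–OH free, C4 and C5 silylated) undergoes dye-sensitised photooxygenation in the presence of Ti(OiPr)4. The hydroxyl-steered ene reaction of singlet oxygen puts a hydroperoxide on C2 and shifts the alkene to C1=C6, and titanium transfers the distal oxygen to that alkene on the same face, giving A8.
- Merits: absolute configuration comes from the chiral pool, which is more certain than an untested asymmetric cycloaddition. C1, C2 and C6 are set in one flask by internal delivery.
- Weak points: C3 of A6 must first be inverted. The ene reaction may abstract hydrogen from C7 rather than C6. A8 has O2 and O3 both free, so that problem is unsolved. The C4 and C5 oxygens are surplus: a trans-diol would have to be turned into the C4=C5 alkene at the end beside an oxirane and two benzoates, and the usual dideoxygenation reagents attack oxiranes or need a cis-diol. An estimated 13–15 steps are required.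
- Comparison: the chosen plan introduces only the oxygens the target has, carries C4=C5 from the start and is shorter, at the price of having to develop the enantiocontrol.

Key step: step 3

Assumption: one enantiomer of the ligand leads to 6 in the (3aS,7aR) series through the endo adduct 5 (the exo adduct on the opposite pyrone face would give the same 6). That enantiomer is chosen by trial.

## Route

Step 1
Reactants: 1 2,2-dimethyl-1,3-dioxolane
Product: 2 4-chloro-2,2-dimethyl-1,3-dioxolane (racemic)
Conditions: SO2Cl2 (0.8 equiv), AIBN (cat.), neat, 60 °C, N2 sweep; distillation
Reagents that add atoms: sulfuryl chloride, O=S(=O)(Cl)Cl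
Why: Free-radical chain chlorination α to ether oxygen, as in the known chlorination of tetrahydrofuran with sulfuryl chloride; only the four equivalent C4/C5 hydrogens are activated (C2 is quaternary), excess 1 holds back dichlorination and the gas sweep keeps HCl from opening the ketal.

Step 2
Reactants: 2 4-chloro-2,2-dimethyl-1,3-dioxolane
Product: 3 2,2-dimethyl-1,3-dioxole
Conditions: KOtBu (1.3 equiv), tetraglyme, 0 → 70 °C, product distilled out; redistilled, stored over K2CO3 at −20 °C
Reagents that add atoms: none
Why: Base-induced 1,2-elimination of HCl from an α-chloro ether to the enol ether, the reaction type by which vinylene carbonate is made from chloroethylene carbonate; the bulky alkoxide disfavours substitution at the acetal carbon and the volatile dioxole leaves the high-boiling solvent as it forms.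

Step 3
Reactants: 3 2,2-dimethyl-1,3-dioxole (3 equiv); 4 methyl 2-oxo-2H-pyran-3-carboxylate
Product: 6 methyl (3aS,7aR)-2,2-dimethyl-3a,7a-dihydro-1,3-benzodioxole-4-carboxylate, via bridged endo lactone 5 (not isolated)
Conditions: Cu(OTf)2 (10 mol%), 2,2′-isopropylidenebis(4-tert-butyl-2-oxazoline) (11 mol%; the enantiomer that gives (3aS,7aR)-6), 4 Å MS, CH2Cl2, −40 → 0 °C; filtration through Et3N-deactivated silica; then PhMe (0.02 M), 100 °C
Reagents that add atoms: none
Why: The lactone and ester carbonyls of 4 chelate the divalent copper centre, which lowers the pyrone LUMO and lets one tert-butyl group of the ligand cover one face of the bound diene; the electron-rich enediol ether 3 then adds across pyrone C6 and C3 (C4 and C1 of the target) in an inverse-electron-demand Diels–Alder reaction that is probably asynchronous, with C3–C4 ahead of C1–C2. The closest known reaction type is the Lewis-acid-catalysed cycloaddition of 3-carbomethoxy-2-pyrone with enol ethers, including variants with copper bis(oxazoline) catalysts. The carbocycle is closed by this intermolecular [4+2] addition (two new C–C bonds, bridged lactone 5), and warming then expels the lactone bridge as CO2 in a retro-[4+2] step that leaves the C1=C6–C5=C4 diene and makes the sequence irreversible. C2 and C3 are cis because the addition is suprafacial on a cyclic (Z)-alkene; their absolute configuration is fixed by the catalyst, through the pyrone face it leaves open together with the endo orientation of the dioxolane. Both selectivities are needed, because the exo adduct formed on the same pyrone face gives the mirror image of 6 once the bridgeheads become sp2; the rigid six-membered chelate and the compact cyclic dienophile, whose two oxygens must lie together either under the diene or away from it, should secure a single orientation. No regiochemical question arises because 3 has a twofold axis through its alkene. Copper is removed before heating and the thermolysis is run dilute and neutral so that the acetal is not opened (aromatisation) and 6 does not dimerise.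

Step 4
Reactants: 6 methyl (3aS,7aR)-2,2-dimethyl-3a,7a-dihydro-1,3-benzodioxole-4-carboxylate
Product: 7 methyl (5R,6S)-5,6-dihydroxycyclohexa-1,3-diene-1-carboxylate
Conditions: Dowex 50W (H+ form), MeOH/H2O 9:1, rt; filtration, NaHCO3; used promptly
Reagents that add atoms: none
Why: Acid-catalysed acetal hydrolysis breaks only the O–CMe2 bonds, so C2 and C3 keep their configuration; the ester conjugated with the diene strongly disfavours the competing ionisation of an allylic C–O bond that aromatises cyclohexadiene cis-diols, which is why the acetal is removed at this oxidation level.

Step 5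
Reactants: 7 methyl (5R,6S)-5,6-dihydroxycyclohexa-1,3-diene-1-carboxylate
Product: 8 methyl (5R,6S)-5-{[tert-butyl(dimethyl)silyl]oxy}-6-hydroxycyclohexa-1,3-diene-1-carboxylate
Conditions: TBSCl (1.05 equiv), imidazole (2.2 equiv), DMF, −30 → 0 °C
Reagents that add atoms: tert-butyldimethylsilyl chloride, CC(C)(C)[Si](C)(C)Cl
Why: Imidazole-mediated silylation is governed by access: the hydroxyl next to the ester-bearing carbon (C2 of the target) is flanked by a substituted sp2 centre and hydrogen-bonded to the ester carbonyl, so the distal C3 hydroxyl reacts first, the pattern generally seen with 3-substituted cyclohexadiene cis-diols; one equivalent at low temperature avoids the bis-ether.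

Step 6
Reactants: 8 methyl (5R,6S)-5-{[tert-butyl(dimethyl)silyl]oxy}-6-hydroxycyclohexa-1,3-diene-1-carboxylate
Product: 9 [(5R,6S)-5-{[tert-butyl(dimethyl)silyl]oxy}-6-hydroxycyclohexa-1,3-dien-1-yl]methanol
Conditions: iBu2AlH (3.5 equiv), CH2Cl2, −78 → −40 °C; aq. potassium sodium tartrate
Reagents that add atoms: none
Why: 1,2-Reduction of a conjugated ester to the allylic alcohol by iBu2AlH at low temperature; the free secondary hydroxyl is only converted to its aluminium alkoxide, the silyl ether is inert, and the neutral tartrate work-up spares the now electron-rich dienediol.

Step 7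
Reactants: 9 [(5R,6S)-5-{[tert-butyl(dimethyl)silyl]oxy}-6-hydroxycyclohexa-1,3-dien-1-yl]methanol; 10 benzoyl chloride (1.05 equiv)
Product: 11 [(5R,6S)-5-{[tert-butyl(dimethyl)silyl]oxy}-6-hydroxycyclohexa-1,3-dien-1-yl]methyl benzoate
Conditions: pyridine, CH2Cl2, −40 → 0 °C
Reagents that add atoms: none
Why: Nucleophilic acyl substitution that discriminates by steric access: the primary allylic C7 hydroxyl is acylated at low temperature while the secondary C2 hydroxyl, wedged between C1 and the silyloxy-bearing C3, is left; this also removes C7–OH as a possible directing group before the epoxidation.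

Step 8
Reactants: 11 [(5R,6S)-5-{[tert-butyl(dimethyl)silyl]oxy}-6-hydroxycyclohexa-1,3-dien-1-yl]methyl benzoate
Product: 12 [(1R,2R,3R,6S)-3-{[tert-butyl(dimethyl)silyl]oxy}-2-hydroxy-7-oxabicyclo[4.1.0]hept-4-en-1-yl]methyl benzoate (same geometry as 14; the C1 descriptor is R only because the free C2 hydroxyl changes the CIP ranking)
Conditions: VO(acac)2 (5 mol%), tBuOOH (1.3 equiv, decane), CH2Cl2, 0 °C → rt
Reagents that add atoms: tert-butyl hydroperoxide, CC(C)(C)OO
Why: Vanadium-catalysed hydroxyl-directed epoxidation: the C2 alkoxide binds the pentavalent vanadium tert-butylperoxo species and delivers oxygen to the adjacent C1=C6 bond on its own face, the cis selectivity typical of cyclohex-2-enols and best for a pseudoaxial hydroxyl, which 1,2-allylic strain with the C1 substituent enforces here; this sets C1 and C6 syn to O2, while C4=C5 carries only a silyl ether and is not activated.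

Step 9
Reactants: 12 [(1R,2R,3R,6S)-3-{[tert-butyl(dimethyl)silyl]oxy}-2-hydroxy-7-oxabicyclo[4.1.0]hept-4-en-1-yl]methyl benzoate; 10 benzoyl chloride (2 equiv)
Product: 13 [(1S,2R,3R,6S)-2-(benzoyloxy)-3-{[tert-butyl(dimethyl)silyl]oxy}-7-oxabicyclo[4.1.0]hept-4-en-1-yl]methyl benzoate
Conditions: pyridine, DMAP (0.2 equiv), CH2Cl2, 0 °C → rt
Reagents that add atoms: none
Why: DMAP-catalysed acylation of the only free hydroxyl, so the benzoate can go nowhere but C2; pyridine is too weak a base to start a Payne rearrangement or a silyl shift, and the oxirane is inert to these conditions.

Step 10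
Reactants: 13 [(1S,2R,3R,6S)-2-(benzoyloxy)-3-{[tert-butyl(dimethyl)silyl]oxy}-7-oxabicyclo[4.1.0]hept-4-en-1-yl]methyl benzoate
Product: 14 [(1S,2R,3R,6S)-2-(benzoyloxy)-3-hydroxy-7-oxabicyclo[4.1.0]hept-4-en-1-yl]methyl benzoate
Conditions: Bu4NF (1.5 equiv), AcOH (1.8 equiv), THF, 0 °C → rt
Reagents that add atoms: none
Why: Fluoride cleaves the Si–O bond; the acetic acid buffer protonates the C3 alkoxide as it forms, which suppresses 1,2-benzoyl transfer from O2 to the cis O3 and keeps the medium close to neutral for the vinyl oxirane.

## Compound list

1 | 2,2-dimethyl-1,3-dioxolane | CC1(C)OCCO1 | starting material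
2 | 4-chloro-2,2-dimethyl-1,3-dioxolane (racemic) | CC1(C)OCC(Cl)O1 | intermediate
3 | 2,2-dimethyl-1,3-dioxole | CC1(C)OC=CO1 | intermediate
4 | methyl 2-oxo-2H-pyran-3-carboxylate | COC(=O)C1=CC=COC1=O | starting material
5 | methyl (1R,2S,6R,7S)-4,4-dimethyl-9-oxo-3,5,8-trioxatricyclo[5.2.2.0(2,6)]undec-10-ene-1-carboxylate (endo bridged lactone, dioxolane on the side of the C10=C11 bridge; not isolated) | COC(=O)[C@]12C=C[C@H](OC1=O)[C@H]3OC(C)(C)O[C@@H]23 | intermediate
6 | methyl (3aS,7aR)-2,2-dimethyl-3a,7a-dihydro-1,3-benzodioxole-4-carboxylate | COC(=O)C1=CC=C[C@H]2OC(C)(C)O[C@@H]12 | intermediate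
7 | methyl (5R,6S)-5,6-dihydroxycyclohexa-1,3-diene-1-carboxylate | COC(=O)C1=CC=C[C@@H](O)[C@H]1O | intermediate
8 | methyl (5R,6S)-5-{[tert-butyl(dimethyl)silyl]oxy}-6-hydroxycyclohexa-1,3-diene-1-carboxylate | COC(=O)C1=CC=C[C@@H](O[Si](C)(C)C(C)(C)C)[C@H]1O | intermediate
9 | [(5R,6S)-5-{[tert-butyl(dimethyl)silyl]oxy}-6-hydroxycyclohexa-1,3-dien-1-yl]methanol | OCC1=CC=C[C@@H](O[Si](C)(C)C(C)(C)C)[C@H]1O | intermediate
10 | benzoyl chloride | O=C(Cl)c1ccccc1 | starting material
11 | [(5R,6S)-5-{[tert-butyl(dimethyl)silyl]oxy}-6-hydroxycyclohexa-1,3-dien-1-yl]methyl benzoate | O=C(OCC1=CC=C[C@@H](O[Si](C)(C)C(C)(C)C)[C@H]1O)c1ccccc1 | intermediate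
12 | [(1R,2R,3R,6S)-3-{[tert-butyl(dimethyl)silyl]oxy}-2-hydroxy-7-oxabicyclo[4.1.0]hept-4-en-1-yl]methyl benzoate | O=C(OC[C@]12O[C@H]1C=C[C@@H](O[Si](C)(C)C(C)(C)C)[C@H]2O)c1ccccc1 | intermediate
13 | [(1S,2R,3R,6S)-2-(benzoyloxy)-3-{[tert-butyl(dimethyl)silyl]oxy}-7-oxabicyclo[4.1.0]hept-4-en-1-yl]methyl benzoate | O=C(OC[C@]12O[C@H]1C=C[C@@H](O[Si](C)(C)C(C)(C)C)[C@H]2OC(=O)c1ccccc1)c1ccccc1 | intermediate
14 | [(1S,2R,3R,6S)-2-(benzoyloxy)-3-hydroxy-7-oxabicyclo[4.1.0]hept-4-en-1-yl]methyl benzoate | O=C(OC[C@]12O[C@H]1C=C[C@@H](O)[C@H]2OC(=O)c1ccccc1)c1ccccc1 | target

## Step count and least certain steps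

Total: 10 steps. Longest linear sequence: 10 steps (1 to 14); 4 and 10 are bought.

**Step 3 (key step).** The likely failure is incomplete control of the pyrone face or of the endo/exo orientation; either lowers the enantiopurity of 6, because the diastereomeric adducts converge on enantiomeric dienes. The Lewis acid may also oligomerise the enol ether, and the acetal may open with aromatisation during the thermal loss of CO2. Fallback, setting out from 3 and 4 and returning at 6: the cycloaddition is run with achiral Yb(OTf)3 in CH2Cl2 to give the racemic bridged lactone F1, which is heated in dilute toluene to the racemic diene ester F2. The enantiomers of F2 are separated by preparative chromatography on an amylose tris(3,5-dimethylphenylcarbamate) stationary phase, which delivers 6.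

**Step 2.** The alkoxide may substitute at the acetal carbon in place of eliminating, tert-butanol may co-distil, and the volatile, acid-sensitive dioxole may be lost on isolation. Fallback, setting out from 2 and returning at 3: the chloride is displaced with KOAc (18-crown-6, MeCN) to give 2,2-dimethyl-1,3-dioxolan-4-yl acetate F3, and gas-phase ester pyrolysis in a flow tube (about 450 °C) eliminates acetic acid through the cyclic syn mechanism and gives 3 free of alcohol.

**Step 8.** The doubly allylic C2 carbinol may be oxidised to the dienone (which would tautomerise to a phenol) in competition with oxygen transfer, and a second, slower epoxidation at C4=C5 may follow. Fallback, setting out from 9 and returning at 13: a Katsuki–Sharpless epoxidation of 9 with Ti(OiPr)4, diisopropyl tartrate (the antipode that gives F4) and tBuOOH (4 Å MS, CH2Cl2, −20 °C) moves the directing role to the primary C7 alkoxide, which reaches only C1=C6; the tartrate selects the face syn to O2 and O3 and does not oxidise the carbinol. This gives the epoxy diol (1R,2R,3R,6S)-3-{[tert-butyl(dimethyl)silyl]oxy}-1-(hydroxymethyl)-7-oxabicyclo[4.1.0]hept-4-en-2-ol F4. Benzoylation of both hydroxyls with excess 10, pyridine and DMAP gives 13.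

**Step 10.** The benzoyl group may move from O2 to O3 through the transient C3 alkoxide, and fluoride or acetate may open the vinyl oxirane. Fallback, setting out from 12 and returning at 14: the silyl group is removed first with Bu4NF/AcOH, when no vicinal ester is present, to give [(1R,2R,3R,6S)-2,3-dihydroxy-7-oxabicyclo[4.1.0]hept-4-en-1-yl]methyl benzoate F5. Trimethyl orthobenzoate and catalytic PPTS convert it into the cyclic 2,3-orthobenzoate F6 (both epimers at the orthoester carbon), which is opened with aqueous acetic acid at room temperature. The hemiorthoester is expected to collapse to the ester on the pseudoaxial oxygen, which 1,2-strain with the C1 substituents makes O2, giving 14.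

## Further compounds

F1 | step 3 | racemic methyl 4,4-dimethyl-9-oxo-3,5,8-trioxatricyclo[5.2.2.0(2,6)]undec-10-ene-1-carboxylate (endo; one enantiomer drawn) | COC(=O)[C@]12C=C[C@H](OC1=O)[C@H]3OC(C)(C)O[C@@H]23
F2 | step 3 | racemic methyl cis-2,2-dimethyl-3a,7a-dihydro-1,3-benzodioxole-4-carboxylate (one enantiomer drawn) | COC(=O)C1=CC=C[C@H]2OC(C)(C)O[C@@H]12
F3 | step 2 | 2,2-dimethyl-1,3-dioxolan-4-yl acetate (racemic) | CC(=O)OC1COC(C)(C)O1
F4 | step 8 | (1R,2R,3R,6S)-3-{[tert-butyl(dimethyl)silyl]oxy}-1-(hydroxymethyl)-7-oxabicyclo[4.1.0]hept-4-en-2-ol | OC[C@]12O[C@H]1C=C[C@@H](O[Si](C)(C)C(C)(C)C)[C@H]2O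
F5 | step 10 | [(1R,2R,3R,6S)-2,3-dihydroxy-7-oxabicyclo[4.1.0]hept-4-en-1-yl]methyl benzoate | O=C(OC[C@]12O[C@H]1C=C[C@@H](O)[C@H]2O)c1ccccc1
F6 | step 10 | cyclic 2,3-(methyl orthobenzoate) of F5 (2-methoxy-2-phenyl-1,3-dioxolane fused at C2/C3, both epimers at the orthoester carbon) | O=C(OC[C@]12O[C@H]1C=C[C@H]3OC(OC)(c4ccccc4)O[C@@H]23)c1ccccc1
A1 | alternative 1 | (Z)-allyl tetrahydrothiophenium bromide carrying the 2,2-dimethyl-1,3-dioxan-5-one (C1 ketone, O7/O2 acetal) and the C3 tert-butyldimethylsilyl ether | CC1(C)OCC(=O)[C@H](O1)[C@H](O[Si](C)(C)C(C)(C)C)/C=C\C[S+]1CCCC1.[Br-]
A2 | alternative 1 | epoxycyclohexene with O7/O2 acetonide and C3 tert-butyldimethylsilyl ether | CC1(C)OC[C@]23O[C@H]2C=C[C@@H](O[Si](C)(C)C(C)(C)C)[C@H]3O1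
A3 | alternative 2 | furan | c1ccoc1
A4 | alternative 2 | (E)-3-(benzoyloxy)acrolein | O=C/C=C/OC(=O)c1ccccc1
A5 | alternative 2 | endo-formyl, exo-benzoyloxy 7-oxabicyclo[2.2.1]hept-5-ene | O=C[C@H]1[C@H](OC(=O)c2ccccc2)[C@H]2C=C[C@@H]1O2
A6 | alternative 3 | shikimic acid | O=C(O)C1=C[C@@H](O)[C@@H](O)[C@H](O)C1
A7 | alternative 3 | 3-epi-shikimate-derived allylic alcohol (C7 benzoate, C3 hydroxyl free, C4 and C5 tert-butyldimethylsilyl ethers) | O=C(OCC1=C[C@H](O)[C@@H](O[Si](C)(C)C(C)(C)C)[C@H](O[Si](C)(C)C(C)(C)C)C1)c1ccccc1
A8 | alternative 3 | 1,6-epoxy-2,3-diol with the 4,5-diol as bis(tert-butyldimethylsilyl) ether and the C7 benzoate | O=C(OC[C@]12O[C@H]1[C@@H](O[Si](C)(C)C(C)(C)C)[C@H](O[Si](C)(C)C(C)(C)C)[C@@H](O)[C@H]2O)c1ccccc1
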